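**Plan** (flavanone numbering, second unit double-primed; BINAP = 2,2'-bis(diphenylphosphino)-1,1'-binaphthyl)
Retrosynthesis: the four phenols are masked as benzyl ethers. O1–C8a and O1''–C8a'' are cut first (SNAr), then C4–C4a and C4''–C4a'' (aryl Grignard reagent on a Weinreb amide), and last C3–C3'' (enolate dimerisation).
Enabling feature: C2 and C2'' are oxygen-bearing benzylic carbons β to the carbonyl of their own ring C (C4, C4'') and, across C3–C3'', γ to the carbonyl of the other ring C. The core C2–C3(C4)–C3''(C4'')–C2'' is thus a 2,3-diaroylsuccinate at a lower oxidation level, and C3/C3'' epimerise while the ketones are present.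
Forward order: C3–C3'' bond, then double ketone hydrogenation closing two temporary γ-lactone rings (cis-fused 3,7-dioxabicyclo[3.3.0]octane-2,6-dione). Lactone opening, attachment of both rings A, closure of both rings C and debenzylation follow.
Stereochemistry: C2 and C2'' (R,R) come from the (S)-BINAP ligand, and their C–O bonds are never broken afterwards. C3 and C3'' are parked as R,R (2,3-cis) by the dynamic resolution and the cis ring fusion, then turned into S,S (2,3-trans) by thermodynamic enolisation of the chromanones.

Key step: step 3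

Assumption: RuCl2[(S)-BINAP] is taken to act on 4 in the sense known for simple aroylacetates ((S)-ligand gives the (R)-3-aryl-3-hydroxy ester) and to favour the syn hydroxy ester; were the sense opposite, the (R)-ligand would be used.

Step 1
Reactants: 1 1-[4-(benzyloxy)phenyl]ethan-1-one
Product: 2 ethyl 3-[4-(benzyloxy)phenyl]-3-oxopropanoate
Conditions: NaH (2.2 equiv), (EtO)2CO, THF, reflux; aq HCl quench, 0 °C
Reagents that add atoms: diethyl carbonate, CCOC(=O)OCC
Why: Crossed Claisen condensation of the methyl ketone enolate with a non-enolisable carbonate, driven to completion by deprotonation of the β-keto ester formed; no stereocentre arises.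

Step 2
Reactants: 2 ethyl 3-[4-(benzyloxy)phenyl]-3-oxopropanoate (two molecules)
Product: 4 diethyl 2,3-bis[4-(benzyloxy)benzoyl]butanedioate (stereolabile meso/dl mixture), via iodo keto ester 3 (not isolated)
Conditions: NaH (1.0 equiv), THF, 0 °C; I2 (0.5 equiv), 0 °C to rt
Reagents that add atoms: iodine, [I][I] (its atom is held only in 3 and leaves again as iodide)
Why: Oxidative enolate dimerisation, the classical entry to 2,3-diacylsuccinates, in which half of the sodium enolate is iodinated to 3 and the other half displaces iodide from it (SN2), the new centres C3 and C3'' being doubly activated, stereolabile and deliberately left uncontrolled.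

Step 3
Reactants: 4 diethyl 2,3-bis[4-(benzyloxy)benzoyl]butanedioate
Product: 6 (1R,4R,5R,8R)-4,8-bis[4-(benzyloxy)phenyl]-3,7-dioxabicyclo[3.3.0]octane-2,6-dione (cis-fused, both aryl groups exo), via diol diester 5 (not isolated)
Conditions: H2 (60 atm), RuCl2[(S)-BINAP] (4 mol %), degassed CH2Cl2–EtOH 4:1, 50 °C; then toluene, 80 °C, EtOH distilled off
Reagents that add atoms: none
Why: Proposed new method: RuCl2[(S)-BINAP] and H2 give a ruthenium monohydride that binds each β-keto ester unit of 4 through its ketone and ester oxygens in a six-membered chelate and passes hydride to the ketone face left open by the ligand, while the stereoisomers of 4 interconvert through their enols faster than they are reduced. The closest known reaction type is the Noyori hydrogenation of α-substituted β-keto esters with dynamic kinetic resolution, which includes 2-acylsuccinates that lactonise to paraconic esters, and the racemic reduction and lactonisation of 2,3-diaroylsuccinates is classical furofuran-lignan chemistry; new here is that two ketones and two adjacent stereolabile carbons are processed in one molecule. Each hydroxyl of 5 then displaces ethoxide from the ester of the other half, so both γ-lactone rings close by 5-exo-trig acyl substitution. C4 and C8 of 6 (later C2'' and C2) are fixed as R by the ligand, in the sense known for aroylacetates. C1 and C5 (later C3 and C3'') are fixed by the dynamic resolution, expected to give the syn hydroxy ester at both units, and are filtered by ring strain, because only a like-configured pair can close the second lactone to a cis-fused bicycle, in which syn units place both aryl groups exo on the convex face. The step needs ketone reduction without loss of benzyl ethers and without Paal–Knorr dehydration of the 1,4-diketone, which the homogeneous, acid-free ruthenium system secures, and it needs the same facial sense at both ketones, which the single catalyst secures, a molecule with one wrong carbinol becoming the unsymmetrical exo,endo diastereomer that crystallisation or chromatography removes, so that the enantiomeric purity of 6 should exceed that of a single reduction.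

Step 4
Reactants: 6 (1R,4R,5R,8R)-4,8-bis[4-(benzyloxy)phenyl]-3,7-dioxabicyclo[3.3.0]octane-2,6-dione
Product: 7 (2R,3R)-2,3-bis{(R)-[4-(benzyloxy)phenyl](hydroxy)methyl}-N1,N4-dimethoxy-N1,N4-dimethylbutanediamide
Conditions: MeNH(OMe)·HCl (6 equiv), Me3Al (6 equiv), CH2Cl2, 0 °C to rt; aq potassium sodium tartrate work-up; crude used at once
Reagents that add atoms: N,O-dimethylhydroxylamine hydrochloride, CNOC.Cl
Why: Weinreb aminolysis of a lactone with the aluminium amide cleaves only the two acyl–oxygen bonds, so all four stereocentres are kept, and its Lewis-acidic, non-basic character avoids the Stobbe-type E1cB ring opening that alkoxide or amidine bases would trigger in this β-acyloxy carbonyl array.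

Step 5
Reactants: 7 (2R,3R)-2,3-bis{(R)-[4-(benzyloxy)phenyl](hydroxy)methyl}-N1,N4-dimethoxy-N1,N4-dimethylbutanediamide
Product: 8 (2R,3R)-2,3-bis{(R)-[4-(benzyloxy)phenyl][(triethylsilyl)oxy]methyl}-N1,N4-dimethoxy-N1,N4-dimethylbutanediamide
Conditions: Et3SiOTf (3 equiv), 2,6-lutidine (4 equiv), CH2Cl2, −78 to 0 °C
Reagents that add atoms: triethylsilyl trifluoromethanesulfonate, CC[Si](CC)(CC)OS(=O)(=O)C(F)(F)F
Why: Silyl triflate silylation with a hindered pyridine base caps the crowded benzylic alcohols, which blocks relactonisation of the γ-hydroxy amides and leaves no acidic proton for the organometallic step, without touching any stereocentre.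

Step 6
Reactants: 8 (2R,3R)-2,3-bis{(R)-[4-(benzyloxy)phenyl][(triethylsilyl)oxy]methyl}-N1,N4-dimethoxy-N1,N4-dimethylbutanediamide; 9 4-(benzyloxy)-1-bromo-2-fluorobenzene
Product: 11 (2R,3R)-1,4-bis[4-(benzyloxy)-2-fluorophenyl]-2,3-bis{(R)-[4-(benzyloxy)phenyl][(triethylsilyl)oxy]methyl}butane-1,4-dione, via aryl Grignard reagent 10 (not isolated)
Conditions: 9 (5 equiv), Mg, THF, rt; then 8, THF, 0 °C to rt; sat. aq NH4Cl, 0 °C
Reagents that add atoms: magnesium, [Mg] (held only in 10)
Why: Weinreb ketone synthesis, in which each amide takes up one aryl Grignard reagent and holds it as a magnesium-chelated tetrahedral adduct until the quench, so that no tertiary alcohol forms, the ortho-fluoro Grignard reagent being stable to aryne formation at or below room temperature and the stereocentres being spectators.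

Step 7
Reactants: 11 (2R,3R)-1,4-bis[4-(benzyloxy)-2-fluorophenyl]-2,3-bis{(R)-[4-(benzyloxy)phenyl][(triethylsilyl)oxy]methyl}butane-1,4-dione
Product: 14 (2R,3S,2''R,3''S)-7,7'',4',4'''-tetrakis(benzyloxy)-3,3''-biflavanone (2,3-trans in both units), via diol diketone 12 (not isolated), via cis-cis biflavanone 13 (not isolated)
Conditions: Bu4NF (2.5 equiv), THF, 0 °C to rt; then DBU (0.2 equiv), rt, quenched with AcOH once the cis isomers are consumed
Reagents that add atoms: none
Why: Fluoride strips both silyl groups and each freed C2 oxygen attacks the fluorine-bearing carbon ortho to the ketone of its own unit (intramolecular SNAr, six-membered closure beating the seven-membered alternative at the other ring A) with retention at C2, after which amine-mediated enolisation moves C3 and C3'' from the 2,3-cis (R) to the diequatorial 2,3-trans (S) arrangement under thermodynamic control, an amine being preferred to acid because the C4–C3–C3''–C4'' 1,4-diketone would be open to Paal–Knorr furan formation.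

Step 8
Reactants: 14 (2R,3S,2''R,3''S)-7,7'',4',4'''-tetrakis(benzyloxy)-3,3''-biflavanone
Product: 15 (2R,3S,2''R,3''S)-7,7'',4',4'''-tetrahydroxy-3,3''-biflavanone (CNP0231820.2)
Conditions: H2 (1 atm), Pd/C (10 wt %), EtOAc–MeOH, rt, stopped after uptake of four equivalents
Reagents that add atoms: none
Why: Catalytic hydrogenolysis of aryl benzyl ethers, a standard neutral finish for flavanones, frees the four phenols without acid or base, so neither the enolisable C3/C3'' nor the C2/C2'' centres (labile through opening of ring C to a chalcone) can drift, which is why benzyl was preferred to methyl and its BBr3 cleavage.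

**Compound list**
1 | 1-[4-(benzyloxy)phenyl]ethan-1-one | CC(=O)c1ccc(OCc2ccccc2)cc1 | starting material
2 | ethyl 3-[4-(benzyloxy)phenyl]-3-oxopropanoate | CCOC(=O)CC(=O)c1ccc(OCc2ccccc2)cc1 | intermediate
3 | ethyl 3-[4-(benzyloxy)phenyl]-2-iodo-3-oxopropanoate (racemic, transient in step 2) | CCOC(=O)C(I)C(=O)c1ccc(OCc2ccccc2)cc1 | intermediate
4 | diethyl 2,3-bis[4-(benzyloxy)benzoyl]butanedioate (stereolabile meso/dl mixture) | CCOC(=O)C(C(=O)c1ccc(OCc2ccccc2)cc1)C(C(=O)c1ccc(OCc2ccccc2)cc1)C(=O)OCC | intermediate
5 | diethyl (2R,3R)-2,3-bis{(R)-[4-(benzyloxy)phenyl](hydroxy)methyl}butanedioate (transient in step 3) | CCOC(=O)[C@@H]([C@@H](O)c1ccc(OCc2ccccc2)cc1)[C@H]([C@@H](O)c1ccc(OCc2ccccc2)cc1)C(=O)OCC | intermediate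
6 | (1R,4R,5R,8R)-4,8-bis[4-(benzyloxy)phenyl]-3,7-dioxabicyclo[3.3.0]octane-2,6-dione | O=C1O[C@@H](c2ccc(OCc3ccccc3)cc2)[C@@H]2C(=O)O[C@@H](c3ccc(OCc4ccccc4)cc3)[C@H]12 | intermediate
7 | (2R,3R)-2,3-bis{(R)-[4-(benzyloxy)phenyl](hydroxy)methyl}-N1,N4-dimethoxy-N1,N4-dimethylbutanediamide | CON(C)C(=O)[C@@H]([C@@H](O)c1ccc(OCc2ccccc2)cc1)[C@H]([C@@H](O)c1ccc(OCc2ccccc2)cc1)C(=O)N(C)OC | intermediate
8 | (2R,3R)-2,3-bis{(R)-[4-(benzyloxy)phenyl][(triethylsilyl)oxy]methyl}-N1,N4-dimethoxy-N1,N4-dimethylbutanediamide | CON(C)C(=O)[C@@H]([C@@H](O[Si](CC)(CC)CC)c1ccc(OCc2ccccc2)cc1)[C@H]([C@@H](O[Si](CC)(CC)CC)c1ccc(OCc2ccccc2)cc1)C(=O)N(C)OC | intermediate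
9 | 4-(benzyloxy)-1-bromo-2-fluorobenzene | Fc1cc(OCc2ccccc2)ccc1Br | starting material
10 | [4-(benzyloxy)-2-fluorophenyl]magnesium bromide (transient in step 6) | Fc1cc(OCc2ccccc2)ccc1[Mg]Br | intermediate
11 | (2R,3R)-1,4-bis[4-(benzyloxy)-2-fluorophenyl]-2,3-bis{(R)-[4-(benzyloxy)phenyl][(triethylsilyl)oxy]methyl}butane-1,4-dione | O=C(c1ccc(OCc2ccccc2)cc1F)[C@@H]([C@@H](O[Si](CC)(CC)CC)c1ccc(OCc2ccccc2)cc1)[C@H]([C@@H](O[Si](CC)(CC)CC)c1ccc(OCc2ccccc2)cc1)C(=O)c1ccc(OCc2ccccc2)cc1F | intermediate
12 | (2R,3R)-1,4-bis[4-(benzyloxy)-2-fluorophenyl]-2,3-bis{(R)-[4-(benzyloxy)phenyl](hydroxy)methyl}butane-1,4-dione (transient in step 7) | O=C(c1ccc(OCc2ccccc2)cc1F)[C@@H]([C@@H](O)c1ccc(OCc2ccccc2)cc1)[C@H]([C@@H](O)c1ccc(OCc2ccccc2)cc1)C(=O)c1ccc(OCc2ccccc2)cc1F | intermediate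
13 | (2R,3R,2''R,3''R)-7,7'',4',4'''-tetrakis(benzyloxy)-3,3''-biflavanone (2,3-cis in both units, transient in step 7) | O=C1c2ccc(OCc3ccccc3)cc2O[C@@H](c2ccc(OCc3ccccc3)cc2)[C@H]1[C@H]1C(=O)c2ccc(OCc3ccccc3)cc2O[C@H]1c1ccc(OCc2ccccc2)cc1 | intermediate
14 | (2R,3S,2''R,3''S)-7,7'',4',4'''-tetrakis(benzyloxy)-3,3''-biflavanone (2,3-trans in both units) | O=C1c2ccc(OCc3ccccc3)cc2O[C@@H](c2ccc(OCc3ccccc3)cc2)[C@@H]1[C@@H]1C(=O)c2ccc(OCc3ccccc3)cc2O[C@H]1c1ccc(OCc2ccccc2)cc1 | intermediate
15 | (2R,3S,2''R,3''S)-7,7'',4',4'''-tetrahydroxy-3,3''-biflavanone, that is (2R,2'R,3S,3'S)-7,7'-dihydroxy-2,2'-bis(4-hydroxyphenyl)-[3,3'-bichromane]-4,4'-dione | O=C1c2ccc(O)cc2O[C@@H](c2ccc(O)cc2)[C@@H]1[C@@H]1C(=O)c2ccc(O)cc2O[C@H]1c1ccc(O)cc1 | target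

**Total step count:** 8. **Longest linear sequence:** 8 steps (1 to 15). The Grignard reagent from 9 is made within step 6.

**Steps most likely to fail**

Step 3.
- Reduction may outrun epimerisation, so that unlike-configured C3/C3'' pairs are frozen and the cascade halts after one lactonisation.
- Facial selection at the hindered, α-branched aryl ketones may be weak, or may be overridden by the substrate in the second reduction.
- Adventitious HCl may dehydrate the 1,4-diketone in the Paal–Knorr sense.
- Fallback (racemic reduction plus resolution in place of asymmetric catalysis, all known chemistry). It sets out from 4. NaBH4 in EtOH–THF at 0 °C followed by warming in toluene is the classical reduction–lactonisation of diaroylsuccinates. After crystallisation it should give the racemic exo,exo-dilactone F1. Preparative chromatography on a chiral stationary phase (amylose tris(3,5-dimethylphenylcarbamate) on silica) then delivers the (1R,4R,5R,8R) enantiomer. The route is rejoined at 6.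

Step 7.
- Retro-aldol cleavage or dehydration of the freed β-hydroxy ketone may compete with ring closure.
- Retro-oxa-Michael opening of the chromanone enolate may set in during the equilibration. Either process would erode C2 and C2''.
- Fallback (a change of oxidation level, so that no β-hydroxy ketone meets base). It sets out from 11. HF·pyridine in THF removes the silyl groups under acidic conditions to give 12. Hydroxyl-directed Evans–Saksena reduction with Me4NBH(OAc)3 in MeCN–AcOH takes both ketones to the fluoroaryl tetraol F2. KOtBu in DMF at 80 °C then closes both O1–C8a bonds, by the intramolecular SNAr known for 3-(2-fluorophenyl)propanols, to give the bis(flavan-4-ol) F3. Dess–Martin periodinane reoxidises C4 and C4''. The route is rejoined at 13, which is equilibrated with DBU as in the second stage of step 7.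

Step 6.
- Double addition at two adjacent, heavily flanked amides may be sluggish.
- Base-induced loss of formaldehyde from the N-methoxy group or β-elimination of silanolate may then take over.
- Fallback (aldehyde addition and oxidation in place of acyl substitution). It sets out from 8. iBu2AlH in THF at −78 °C stops at the silylated dialdehyde F4. Its far less hindered formyl groups take up 10 at −78 to 0 °C to give the silylated 1,4-diol F5. Dess–Martin periodinane oxidises both carbinols. The route is rejoined at 11.

**Further compounds**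
F1 | step 3 | racemic (1R*,4R*,5R*,8R*)-4,8-bis[4-(benzyloxy)phenyl]-3,7-dioxabicyclo[3.3.0]octane-2,6-dione, that is 6 together with its (1S,4S,5S,8S) enantiomer (the enantiomer is drawn) | O=C1O[C@H](c2ccc(OCc3ccccc3)cc2)[C@H]2C(=O)O[C@H](c3ccc(OCc4ccccc4)cc3)[C@@H]12
F2 | step 7 | 1,4-bis[4-(benzyloxy)-2-fluorophenyl]-2,3-bis{(R)-[4-(benzyloxy)phenyl](hydroxy)methyl}butane-1,4-diol, backbone centres as in 12, new carbinol centres unassigned | OC(c1ccc(OCc2ccccc2)cc1F)[C@@H]([C@@H](O)c1ccc(OCc2ccccc2)cc1)[C@H]([C@@H](O)c1ccc(OCc2ccccc2)cc1)C(O)c1ccc(OCc2ccccc2)cc1F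
F3 | step 7 | 7,7'',4',4'''-tetrakis(benzyloxy)-3,3''-biflavan-4,4''-diol, C2/C3/C2''/C3'' arranged as in 13, C4 and C4'' unassigned | OC1c2ccc(OCc3ccccc3)cc2O[C@@H](c2ccc(OCc3ccccc3)cc2)[C@H]1[C@H]1C(O)c2ccc(OCc3ccccc3)cc2O[C@H]1c1ccc(OCc2ccccc2)cc1
F4 | step 6 | (2R,3R)-2,3-bis{(R)-[4-(benzyloxy)phenyl][(triethylsilyl)oxy]methyl}butanedial | O=C[C@@H]([C@@H](O[Si](CC)(CC)CC)c1ccc(OCc2ccccc2)cc1)[C@H]([C@@H](O[Si](CC)(CC)CC)c1ccc(OCc2ccccc2)cc1)C=O
F5 | step 6 | 1,4-bis[4-(benzyloxy)-2-fluorophenyl]-2,3-bis{(R)-[4-(benzyloxy)phenyl][(triethylsilyl)oxy]methyl}butane-1,4-diol, backbone centres as in 11, new carbinol centres unassigned | OC(c1ccc(OCc2ccccc2)cc1F)[C@@H]([C@@H](O[Si](CC)(CC)CC)c1ccc(OCc2ccccc2)cc1)[C@H]([C@@H](O[Si](CC)(CC)CC)c1ccc(OCc2ccccc2)cc1)C(O)c1ccc(OCc2ccccc2)cc1F
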